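**Retrosynthetic overview**
1. Gancaonin H comes from isoangustone A. Ring D closes last, on the unprotected tetraphenol, by catechol → o-quinone → o-quinone methide → oxa-6π electrocyclisation.
2. The two prenyl groups come from two C-allyl groups by double cross-metathesis. The C-allyl groups come from the 5-O- and 4'-O-allyl ethers by double Claisen rearrangement, where C6 and C5' are the only open ortho positions.
3. The isoflavone core comes from a flavanone by an oxidative 2→3 aryl shift with trivalent iodine, the laboratory form of the isoflavone synthase step.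
4. The flavanone (ring C) comes from a 2'-hydroxychalcone by oxa-Michael closure, the chalcone isomerase step. The chalcone comes from an acetophenone and O-allylvanillin.
5. Ring order: rings A and B are bought, ring C is formed first, ring D last.

Assumption: gancaonin H has no stereocentre and is achiral, so no enantiomer has to be chosen; the racemic C2 centre of flavanone 6 is erased in step 3.

**Route**

Step 1
Reactants: 1 2',6'-dihydroxy-4'-methoxyacetophenone; 2 allyl bromide
Product: 3 2'-(allyloxy)-6'-hydroxy-4'-methoxyacetophenone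
Conditions: allyl bromide (1.05 equiv), K2CO3 (1.1 equiv), acetone, reflux, 6 h
Reagents that add atoms: allyl bromide (2), C=CCBr
Why: Williamson ether synthesis, in which the two phenols of 1 are equivalent and the OH left after the first allylation is held in a strong hydrogen bond to the ketone, so one equivalent of bromide stops at the mono-ether and no stereocentre is formed.

Step 2
Reactants: 3 2'-(allyloxy)-6'-hydroxy-4'-methoxyacetophenone; 4 4-(allyloxy)-3-methoxybenzaldehyde (O-allylvanillin)
Product: 6 rac-5-(allyloxy)-2-[4-(allyloxy)-3-methoxyphenyl]-7-methoxychroman-4-one, via chalcone 5 (not isolated)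
Conditions: KOH (50% aq), EtOH, rt, 36 h; then AcOH to pH 6–7, reflux, 24 h
Reagents that add atoms: none
Why: Claisen–Schmidt condensation gives the (E)-chalcone 5, and the KOAc buffer made on neutralisation then promotes the 6-endo oxa-Michael closure of ring C, which the 6'-alkoxy group favours by twisting the enone out of plane, while the new C2 stereocentre is left racemic because step 3 makes C2 planar again.

Step 3
Reactants: 6 rac-5-(allyloxy)-2-[4-(allyloxy)-3-methoxyphenyl]-7-methoxychroman-4-one
Product: 8 5-(allyloxy)-3-[4-(allyloxy)-3-methoxyphenyl]-7-methoxy-4H-chromen-4-one, via C3 iodane 7 (not isolated)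
Conditions: PhI(OH)OTs (1.2 equiv), MeCN, reflux, 4 h
Reagents that add atoms: none
Why: Hypervalent-iodine oxidative 1,2-aryl migration of a flavanone, in which the enol of 6 is captured at C3 by the trivalent iodine of Koser's reagent to give 7, the electron-rich 4-alkoxy-3-methoxyphenyl group shifts from C2 to C3 anti to departing PhI through a phenonium ion, the C2 cation stabilised by the ring oxygen loses H3, non-nucleophilic MeCN closes off the ring-contraction path seen in methanol, the terminal allyl ethers are far less nucleophilic than the enol, and both stereocentres disappear.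

Step 4
Reactants: 8 5-(allyloxy)-3-[4-(allyloxy)-3-methoxyphenyl]-7-methoxy-4H-chromen-4-one
Product: 9 6-allyl-3-(3-allyl-4-hydroxy-5-methoxyphenyl)-5-hydroxy-7-methoxy-4H-chromen-4-one
Conditions: PhNEt2, 210 °C, sealed tube under argon, 2 h
Reagents that add atoms: none
Why: Double aromatic Claisen [3,3] rearrangement, in which the 5-O-allyl group can only reach C6 (C4a is blocked) and the 4'-O-allyl group only C5' (C3' carries OMe), each dienone tautomerises at once to its phenol, and so both C-allyl groups are placed with full regiocontrol in one operation without creating a stereocentre.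

Step 5
Reactants: 9 6-allyl-3-(3-allyl-4-hydroxy-5-methoxyphenyl)-5-hydroxy-7-methoxy-4H-chromen-4-one
Product: 10 6-allyl-3-(3-allyl-4,5-dihydroxyphenyl)-5,7-dihydroxy-4H-chromen-4-one (6,5'-diallylorobol)
Conditions: BBr3 (8 equiv), CH2Cl2, −78 °C to rt, 12 h; then ice-water
Reagents that add atoms: none
Why: BBr3 aryl methyl ether cleavage, in which boron binds each OMe oxygen and bromide removes the methyl group by SN2, the chromenone and terminal allyl groups ortho to phenols tolerate the reagent at or below room temperature as in BBr3 demethylations of o-allylanisoles, and the step comes before metathesis because prenyl groups would cyclise to chromans in this acid.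

Step 6
Reactants: 10 6,5'-diallylorobol; 11 2-methyl-2-butene
Product: 12 isoangustone A, 3-[3,4-dihydroxy-5-(3-methylbut-2-enyl)phenyl]-5,7-dihydroxy-6-(3-methylbut-2-enyl)-4H-chromen-4-one
Conditions: second-generation Grubbs catalyst RuCl2(=CHPh)(PCy3)(H2IMes) (2 × 5 mol %), 2-methyl-2-butene/CH2Cl2/THF, 40 °C, sealed tube, 12 h
Reagents that add atoms: 2-methyl-2-butene (11), CC=C(C)C
Why: Double olefin cross-metathesis, in which each terminal allyl group exchanges its =CH2 for the =CMe2 end of the large excess of alkene, volatile propene leaves, homodimers are re-opened by the excess alkene, the trisubstituted product alkenes do not react further, and no E/Z or stereocentre question arises.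

Step 7
Reactants: 12 isoangustone A
Product: 15 gancaonin H, via o-quinone 13 (not isolated), via o-quinone methide 14 (not isolated)
Conditions: Ag2O (1.1 equiv), Na2SO4, THF, 0 °C to rt, dark, 30 min; then Et3N (0.2 equiv), 40 °C, 2 h
Reagents that add atoms: none
Why: Proposed new method: Ag2O dehydrogenates only the catechol (ring A is a hydrogen-bonded, carbonyl-deactivated resorcinol that Ag2O leaves alone) to o-quinone 13, whose prenyl CH2, allylic and conjugated through the dienone to the C3' carbonyl, tautomerises under amine catalysis to the (Z)-vinyl o-quinone methide 14, which closes by a thermally allowed oxa-6π electrocyclisation that restores aromaticity, forms ring D at O4' only, leaves the ring A prenyl group untouched and creates no stereocentre; the closest known reaction types are the base-induced isomerisation of prenyl-1,4-benzoquinones to 6-chromenols and the DDQ cyclodehydrogenation of o-prenylphenols.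

**Compound list**
1 | 2',6'-dihydroxy-4'-methoxyacetophenone | CC(=O)c1c(O)cc(OC)cc1O | starting material
2 | allyl bromide | C=CCBr | starting material
3 | 2'-(allyloxy)-6'-hydroxy-4'-methoxyacetophenone | CC(=O)c1c(O)cc(OC)cc1OCC=C | intermediate
4 | 4-(allyloxy)-3-methoxybenzaldehyde | C=CCOc1ccc(C=O)cc1OC | starting material
5 | (E)-1-[2-(allyloxy)-6-hydroxy-4-methoxyphenyl]-3-[4-(allyloxy)-3-methoxyphenyl]prop-2-en-1-one | C=CCOc1ccc(/C=C/C(=O)c2c(O)cc(OC)cc2OCC=C)cc1OC | intermediate (not isolated)
6 | rac-5-(allyloxy)-2-[4-(allyloxy)-3-methoxyphenyl]-7-methoxychroman-4-one | C=CCOc1ccc(C2CC(=O)c3c(OCC=C)cc(OC)cc3O2)cc1OC | intermediate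
7 | 3-[phenyl(tosyloxy)-λ3-iodanyl] derivative of 6 (racemic; C3 epimerises through the enol, the 2,3-trans form migrates) | C=CCOc1ccc(C2Oc3cc(OC)cc(OCC=C)c3C(=O)C2I(OS(=O)(=O)c2ccc(C)cc2)c2ccccc2)cc1OC | intermediate (not isolated)
8 | 5-(allyloxy)-3-[4-(allyloxy)-3-methoxyphenyl]-7-methoxy-4H-chromen-4-one | C=CCOc1ccc(-c2coc3cc(OC)cc(OCC=C)c3c2=O)cc1OC | intermediate
9 | 6-allyl-3-(3-allyl-4-hydroxy-5-methoxyphenyl)-5-hydroxy-7-methoxy-4H-chromen-4-one | C=CCc1c(OC)cc2occ(-c3cc(CC=C)c(O)c(OC)c3)c(=O)c2c1O | intermediate
10 | 6-allyl-3-(3-allyl-4,5-dihydroxyphenyl)-5,7-dihydroxy-4H-chromen-4-one | C=CCc1c(O)cc2occ(-c3cc(O)c(O)c(CC=C)c3)c(=O)c2c1O | intermediate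
11 | 2-methyl-2-butene | CC=C(C)C | starting material
12 | isoangustone A | CC(C)=CCc1c(O)cc2occ(-c3cc(O)c(O)c(CC=C(C)C)c3)c(=O)c2c1O | intermediate
13 | ring B o-quinone of 12, 3-(3-methylbut-2-enyl)-5-(chromenon-3-yl)cyclohexa-3,5-diene-1,2-dione | CC(C)=CCC1=CC(c2coc3cc(O)c(CC=C(C)C)c(O)c3c2=O)=CC(=O)C1=O | intermediate (not isolated)
14 | (Z)-2-hydroxy-6-(3-methylbut-2-enylidene)cyclohexa-2,4-dienone tautomer of 13 (o-quinone methide) | CC(C)=C/C=C1/C=C(c2coc3cc(O)c(CC=C(C)C)c(O)c3c2=O)C=C(O)C1=O | intermediate (not isolated)
15 | gancaonin H (achiral) | CC(C)=CCc1c(O)cc2occ(-c3cc(O)c4c(c3)C=CC(C)(C)O4)c(=O)c2c1O | target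

**Step count**
Total steps: 7. Longest linear sequence: 7 (1 → 15).

**The three steps most likely to fail, with fallbacks**

Step 3, the aryl shift on the flavanone. Three things can go wrong:
- 2,3-dehydrogenation to the flavone competes with the shift.
- The trialkoxy ring A may be attacked by trivalent iodine to give a diaryliodonium salt.
- The allyl ethers may be slowly consumed.

The fallback sets out from chalcone 5 and comes back at isoflavone 8. It carries out the shift on the open chain and closes ring C afterwards, so no flavone can form. Step 2 is stopped before the acetic acid stage and 5 is isolated. Ac2O/pyridine then gives the 2'-O-acetylchalcone F1. PhI(OAc)2 and TsOH·H2O in MeOH/HC(OMe)3 add iodine and methanol across the enone, and the aryl group moves from C-beta to C-alpha, giving the rearranged dimethyl acetal F2. Aqueous NaOH followed by HCl/MeOH at reflux frees the phenol and closes the pyranone to 8.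

Step 7, the unprotected oxidation and electrocyclisation. Quinone 13 is a strong electrophile. It may be attacked by ring A phenols or dimerise before it tautomerises, and the acidic 7-OH can bind silver. The catechol 12 is also air-sensitive.

The fallback sets out from 3 and comes back at o-quinone 13. It never makes a catechol, because the ring B oxygen and the quinone arrive together by ortho-oxygenation of a monophenol.
- Compound 3 is condensed, as in step 2, with 4-(allyloxy)benzaldehyde F5 (bought) through the chalcone F6 to the flavanone F7.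
- PhI(OH)OTs in MeCN gives the isoflavone F8.
- Heating in PhNEt2 gives the double Claisen product F9.
- BBr3 removes the single methyl group to give 6,3'-diallylgenistein F10.
- Cross-metathesis with 11 gives lupalbigenin F11.
- IBX (2-iodoxybenzoic acid, 1.1 equiv) in DMF at rt delivers oxygen to the only free ortho position of the electron-rich ring B phenol. The carbonyl-deactivated ring A phenols do not react. This gives 13 under neutral to weakly acidic conditions, and 13 goes on through 14 to 15.

Step 6, metathesis on a free catechol. The catechol may chelate and deactivate ruthenium, and 10 is poorly soluble. The fallback sets out from 10 and comes back at 12, keeping the phenols away from the carbene. Ac2O/pyridine/DMAP gives 6,5'-diallylorobol tetraacetate F3, which dissolves readily in CH2Cl2/2-methyl-2-butene. Double cross-metathesis of F3 gives isoangustone A tetraacetate F4. K2CO3 in degassed MeOH at 0 °C then removes all four acetates to give 12.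

**Further compounds**
F1 | step 3 | (E)-2'-O-acetyl derivative of chalcone 5 | C=CCOc1ccc(/C=C/C(=O)c2c(OC(C)=O)cc(OC)cc2OCC=C)cc1OC
F2 | step 3 | rac-1-[2-acetoxy-6-(allyloxy)-4-methoxyphenyl]-2-[4-(allyloxy)-3-methoxyphenyl]-3,3-dimethoxypropan-1-one | C=CCOc1ccc(C(C(OC)OC)C(=O)c2c(OC(C)=O)cc(OC)cc2OCC=C)cc1OC
F3 | step 6 | 6,5'-diallylorobol tetraacetate | C=CCc1c(OC(C)=O)cc2occ(-c3cc(OC(C)=O)c(OC(C)=O)c(CC=C)c3)c(=O)c2c1OC(C)=O
F4 | step 6 | isoangustone A tetraacetate | CC(C)=CCc1c(OC(C)=O)cc2occ(-c3cc(OC(C)=O)c(OC(C)=O)c(CC=C(C)C)c3)c(=O)c2c1OC(C)=O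
F5 | step 7 | 4-(allyloxy)benzaldehyde | C=CCOc1ccc(C=O)cc1
F6 | step 7 | (E)-1-[2-(allyloxy)-6-hydroxy-4-methoxyphenyl]-3-[4-(allyloxy)phenyl]prop-2-en-1-one | C=CCOc1ccc(/C=C/C(=O)c2c(O)cc(OC)cc2OCC=C)cc1
F7 | step 7 | rac-5-(allyloxy)-2-[4-(allyloxy)phenyl]-7-methoxychroman-4-one | C=CCOc1ccc(C2CC(=O)c3c(OCC=C)cc(OC)cc3O2)cc1
F8 | step 7 | 5-(allyloxy)-3-[4-(allyloxy)phenyl]-7-methoxy-4H-chromen-4-one | C=CCOc1ccc(-c2coc3cc(OC)cc(OCC=C)c3c2=O)cc1
F9 | step 7 | 6-allyl-3-(3-allyl-4-hydroxyphenyl)-5-hydroxy-7-methoxy-4H-chromen-4-one | C=CCc1c(OC)cc2occ(-c3ccc(O)c(CC=C)c3)c(=O)c2c1O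
F10 | step 7 | 6,3'-diallylgenistein | C=CCc1c(O)cc2occ(-c3ccc(O)c(CC=C)c3)c(=O)c2c1O
F11 | step 7 | lupalbigenin (6,3'-diprenylgenistein) | CC(C)=CCc1c(O)cc2occ(-c3ccc(O)c(CC=C(C)C)c3)c(=O)c2c1O
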